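(The data were computed for substances that don't exist, and the scatter is random.)

In a one-step world, with target and side product A each drawn from the starting material by a first-order step, their ratio stands from the first minute at the ratio of the two rate constants, the selectivity factor. The flask I was asked about did not read like that.

- autumn: starting material 27 mM; the very flask that is asked about, followed so far
- flask: starting material 27 mM; time 8.0 d

autumn run (percent of the starting material charged)

| time / h | side product A / % | target / % |
|---|---|---|
| 3.00 | 1 | 0 |
| 6.00 | 0 | 2 |
| 15.0 | 10 | 0 |
| 30.0 | 18 | 6 |

(each reading ± 2 percentage points)

- a species is counted by the starting material in it: one homo dimer or side product B counts as two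
- the numbers in the tables scatter with a standard deviation of 2 percentage points
- on the list of suspects stand: starting material -> target; intermediate A -> intermediate C; starting material <-> intermediate B; intermediate A <-> intermediate D; starting material <-> intermediate A; intermediate B <-> intermediate D; starting material + intermediate C -> side product B; 2 starting material -> homo dimer; intermediate C -> side product A

- ratio of side product A to target at 3.0 h
- ratio of side product A to target at 20 h
- ratio of side product A to target at 8.0 d

In the autumn run I drew the target as a line through the origin, rising by 0.00164 /h of the charge. Side product A lay flat within the scatter up to a knee I put at 6.00 h, then climbed by 0.0111 /h. So my two lines crossed near 7.04 h. Beyond 15.0 h the readings gave a slope of 0.00533 /h, smaller than before. I let the ratio run toward the late slope ratio, the slope of side product A beyond 15.0 h over the slope of the target line, 3.25, a reading that carries the scatter.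

The forecast gave 0.4, 3.3 and 4.2, the last higher than my level: “The ratio approaches the branching ratio, about 4, perhaps higher as the bimolecular losses fade.”

The flask gave 0.251, 2.87 and 6.50.

    starting material → target (k = 7.46 × 10⁻⁵ /min)
    intermediate A → intermediate C (k = 0.00207 /min)
    starting material ⇌ intermediate B (K = 0.107, k = 7.15 × 10⁻⁴ /min)
    intermediate A ⇌ intermediate D (k = 0.00131 /min)
    starting material ⇌ intermediate A (K = 0.702, k = 8.95 × 10⁻⁴ /min)
    intermediate B ⇌ intermediate D (K = 14.0, k = 3.62 × 10⁻⁴ /min)
    starting material + intermediate C → side product B (k = 0.0962 /M/min)
    2 starting material → homo dimer (k = 0.0203 /M/min)
    intermediate C → side product A (k = 0.00255 /min)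

At 8.0 d the flask stood at twice my 3.25, and the neighbour flask with 6.8 mM of starting material stood at 7.12, or 2.19 times 3.25. In the flask, intermediate C had a half-life of 0.19 d by the step to side product B, with the other concentrations as charged, about the same as the 0.189 d by the step to side product A. Side product B reached 13.4 % in the flask and 7.06 % in the neighbour flask.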